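**Plan**

- Cuts, in retrosynthetic order: all benzyl ethers and four capping bromines; the interflavan bond C4(middle)–C6(bottom); the aryl ether bond O1–C8a of ring C of the middle unit; C4–C4a of the middle unit; the interflavan bond C4(top)–C8(middle).
- Enabling feature: in ring A of the middle unit, C8a lies between C8 (carrying the top unit) and C4a (carrying C4) and is meta to the oxygens on C5 and C7. A fluorine at C8a steers the first union to C8, directs lithiation to C4a, and is finally displaced by the C2 oxygen six atoms away (O–C2–C3–C4–C4a–C8a).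
- Forward order: (+)-catechin gives a C4-activated top unit; Friedel–Crafts union with 5-fluororesorcinol forms C4–C8; fluorine-directed lithiation and addition to an aldol-derived aldehyde forms C4a–C4 with C4 already a carbinol; intramolecular SNAr closes ring C and gives the 4→8 dimer; bromine capping, then the C4 cation and an 8-bromo catechin unit form C4–C6; hydrogenolysis.
- Stereochemistry: top and bottom units are bought as (+)-catechin; C4 of the top unit (3,4-trans) by substrate control; C2 and C3 of the middle unit from one Evans syn-aldol (auxiliary from L-phenylalanine), the syn pair becoming 2,3-cis because the C2–O bond is never broken; C4 of the middle unit (3,4-trans) by substrate control in the ring C cation.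

Key step: step 12

Remark: C4 of acetal 4 and C4 of the middle unit in 18–21 are carried as epimer mixtures (left undefined in the SMILES), because each of these centres is ionised later (steps 4 and 15).

**Route**

Step 1
Reactants: 1 (+)-catechin
Product: 2 5,7,3',4'-tetra-O-benzyl-(+)-catechin
Conditions: BnBr, K2CO3, DMF, 0 °C to rt
Reagents that add atoms: benzyl bromide BrCc1ccccc1
Why: Williamson etherification of the four phenols with a carbonate base should leave the secondary C3 alcohol and both stereocenters untouched.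

Step 2
Reactants: 2 5,7,3',4'-tetra-O-benzyl-(+)-catechin
Product: 3 3,5,7,3',4'-penta-O-benzyl-(+)-catechin
Conditions: NaH, BnBr, Bu4NI (cat.), DMF, 0 °C to rt
Reagents that add atoms: benzyl bromide BrCc1ccccc1
Why: Williamson O-benzylation of the C3 alkoxide blocks the only oxygen of the top unit that could later reach the fluorine-bearing carbon through a five-membered SNAr transition state.

Step 3
Reactants: 3 3,5,7,3',4'-penta-O-benzyl-(+)-catechin
Product: 4 3,5,7,3',4'-penta-O-benzyl-4-(2-ethoxyethoxy)-(+)-catechin (C4 epimers)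
Conditions: DDQ, 2-ethoxyethanol, CH2Cl2, rt
Reagents that add atoms: 2-ethoxyethanol CCOCCO
Why: DDQ benzylic oxidation (hydride abstraction from C4 gives a cation stabilised by the ring A oxygens) with capture by the alcohol should install the C4 leaving group, whose configuration does not matter.

Step 4
Reactants: 4 3,5,7,3',4'-penta-O-benzyl-4-(2-ethoxyethoxy)-(+)-catechin, 5 5-fluororesorcinol
Product: 6 4α-(2-fluoro-4,6-dihydroxyphenyl)-3,5,7,3',4'-penta-O-benzyl-(+)-catechin (3,4-trans)
Conditions: 5 (5 equiv), BF3·OEt2 (0.3 equiv), CH2Cl2–THF, −20 °C to 0 °C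
Reagents that add atoms: none
Why: Friedel–Crafts alkylation by the ring C benzylic cation, in which the free resorcinol should outpace the benzylated ring A of 4 and react at a carbon para to one OH and ortho to fluorine (the two such carbons are equivalent), on the face of C4 opposite the C3 benzyloxy group, so that the 3,4-trans centre is set by substrate control.

Step 5
Reactants: 6 4α-(2-fluoro-4,6-dihydroxyphenyl)-3,5,7,3',4'-penta-O-benzyl-(+)-catechin
Product: 7 4α-[2-fluoro-4,6-bis(benzyloxy)phenyl]-3,5,7,3',4'-penta-O-benzyl-(+)-catechin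
Conditions: BnBr, K2CO3, DMF, rt
Reagents that add atoms: benzyl bromide BrCc1ccccc1
Why: Williamson etherification of the two phenols should give the base-stable, fully benzylated arene needed for lithiation.

Step 6
Reactants: 8 (S)-4-benzyloxazolidin-2-one, 9 benzyloxyacetyl chloride
Product: 10 (S)-4-benzyl-3-(benzyloxyacetyl)oxazolidin-2-one
Conditions: n-BuLi, THF, −78 °C; then 9, −78 °C to 0 °C
Reagents that add atoms: none
Why: N-acylation of the lithiated oxazolidinone by the acid chloride should give the glycolate imide without touching the auxiliary stereocenter.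

Step 7
Reactants: 10 (S)-4-benzyl-3-(benzyloxyacetyl)oxazolidin-2-one, 11 3,4-bis(benzyloxy)benzaldehyde
Product: 13 (S)-4-benzyl-3-[(2S,3R)-2-(benzyloxy)-3-[3,4-bis(benzyloxy)phenyl]-3-hydroxypropanoyl]oxazolidin-2-one, via dibutylboron Z-enolate 12 (not isolated)
Conditions: Bu2BOTf, Et3N, CH2Cl2, −78 °C to 0 °C; then 11, −78 °C to 0 °C; H2O2, MeOH, pH 7 buffer
Reagents that add atoms: none
Why: Evans syn-aldol in which the boron Z-enolate reacts through a chair Zimmerman–Traxler transition state on the face away from the benzyl group of the auxiliary, which should set the future C3 (ether) and C2 (carbinol) centres of the middle unit in one event as the syn pair.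

Step 8
Reactants: 13 (S)-4-benzyl-3-[(2S,3R)-2-(benzyloxy)-3-[3,4-bis(benzyloxy)phenyl]-3-hydroxypropanoyl]oxazolidin-2-one
Product: 14 (2S,3R)-2-(benzyloxy)-3-[3,4-bis(benzyloxy)phenyl]-3-hydroxy-N-methoxy-N-methylpropanamide
Conditions: MeNH(OMe)·HCl, AlMe3, THF, 0 °C to rt
Reagents that add atoms: N,O-dimethylhydroxylamine hydrochloride CNOC.Cl
Why: Weinreb transamidation by the aluminium amide at the exocyclic imide carbonyl, assisted by the neighbouring aluminium alkoxide, should release the auxiliary without affecting either stereocenter.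

Step 9
Reactants: 14 (2S,3R)-2-(benzyloxy)-3-[3,4-bis(benzyloxy)phenyl]-3-hydroxy-N-methoxy-N-methylpropanamide
Product: 15 (2S,3R)-2-(benzyloxy)-3-[3,4-bis(benzyloxy)phenyl]-3-(tert-butyldimethylsilyloxy)-N-methoxy-N-methylpropanamide
Conditions: TBSOTf, 2,6-lutidine, CH2Cl2, 0 °C
Reagents that add atoms: tert-butyldimethylsilyl trifluoromethanesulfonate CC(C)(C)[Si](C)(C)OS(=O)(=O)C(F)(F)F
Why: O-silylation masks the future O1 with a group that is inert to the aryllithium and orthogonal to the benzyl ether on the future C3 oxygen.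

Step 10
Reactants: 15 (2S,3R)-2-(benzyloxy)-3-[3,4-bis(benzyloxy)phenyl]-3-(tert-butyldimethylsilyloxy)-N-methoxy-N-methylpropanamide
Product: 16 (2S,3R)-2-(benzyloxy)-3-[3,4-bis(benzyloxy)phenyl]-3-(tert-butyldimethylsilyloxy)propanal
Conditions: i-Bu2AlH, THF, −78 °C
Reagents that add atoms: none
Why: Reduction of the Weinreb amide stops at the chelated tetrahedral intermediate and should release the α-alkoxy aldehyde on work-up without epimerisation when kept cold and used crude.

Step 11
Reactants: 7 4α-[2-fluoro-4,6-bis(benzyloxy)phenyl]-3,5,7,3',4'-penta-O-benzyl-(+)-catechin, 16 (2S,3R)-2-(benzyloxy)-3-[3,4-bis(benzyloxy)phenyl]-3-(tert-butyldimethylsilyloxy)propanal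
Product: 19 open-chain 1,3-diol (1-aryl-2-benzyloxy-3-[3,4-bis(benzyloxy)phenyl]propane-1,3-diol; aryl = 2-fluoro-4,6-bis(benzyloxy)-3-(penta-O-benzylcatechin-4α-yl)phenyl; C1 epimers), via aryllithium 17 (not isolated), via silyl ether carbinol 18 (not isolated)
Conditions: n-BuLi, THF, −78 °C; then 16, −78 °C; AcOH, then Bu4NF, 0 °C to rt
Reagents that add atoms: none
Why: Directed ortho-metalation removes the one ring proton flanked by fluorine and a benzyloxy group, the aryllithium adds 1,2 to the aldehyde, and fluoride cleaves the silyl ether; the new carbinol centre (future C4) forms as a mixture, which is of no consequence.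

Step 12
Reactants: 19 open-chain 1,3-diol
Product: 20 penta-O-benzylcatechin-(4α→8)-3,5,7,3',4'-penta-O-benzyl-4-hydroxyepicatechin (C4 epimers)
Conditions: KH, 18-crown-6, THF, 0 °C to 50 °C
Reagents that add atoms: none
Why: KH deprotonates both hydroxyl groups, and the C2 alkoxide adds to the fluorine-bearing carbon C8a to give a Meisenheimer anion that expels fluoride (addition–elimination SNAr), an aryne route being excluded because both carbons ortho to fluorine are substituted. The closest known reaction type is the intramolecular SNAr pyran closure of 3,5-dialkoxyfluorobenzenes carrying a 3-hydroxypropyl chain, as used for flavan-3-ols. Ring C closes in a 6-exo-trig mode (O–C2–C3–C4–C4a–C8a, the accepting π bond C8a=C8 lying outside the new ring). No stereocenter is formed; C2 and C3 keep the aldol configuration because no bond to either carbon is broken, so the syn pair becomes the 2,3-cis (epicatechin-type) ring. The step needs chemoselectivity among the oxygen nucleophiles and an arene that accepts the charge: only the C2 alkoxide can reach C8a (the C4 alkoxide would form a four-membered ring, both C3 oxygens are benzylated), and the two benzyloxy groups are meta to fluorine, where they stabilise the anionic intermediate inductively without donating into the attacked carbon. Because fluorine fixes which carbon receives oxygen, the top unit sits unambiguously at C8 and the carbinol carbon at C4.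

Step 13
Reactants: 20 penta-O-benzylcatechin-(4α→8)-3,5,7,3',4'-penta-O-benzyl-4-hydroxyepicatechin
Product: 21 tribromide of 20 (Br at C6 and C8 of the top unit and at C6 of the middle unit)
Conditions: NBS (3.1 equiv), CH2Cl2, −78 °C to 0 °C
Reagents that add atoms: N-bromosuccinimide O=C1CCC(=O)N1Br
Why: Electrophilic aromatic bromination at the three ring A carbons flanked by two oxygens caps every nucleophilic site of the electrophile, so that the cation of step 15 cannot condense with itself.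

Step 14
Reactants: 2 5,7,3',4'-tetra-O-benzyl-(+)-catechin
Product: 22 8-bromo-5,7,3',4'-tetra-O-benzyl-(+)-catechin
Conditions: NBS (1.0 equiv), CH2Cl2, −78 °C to rt
Reagents that add atoms: N-bromosuccinimide O=C1CCC(=O)N1Br
Why: Electrophilic bromination should take the less hindered ring A carbon C8 (between C8a and C7–OBn) before C6 (between two benzyloxy groups), which leaves C6 as the only ring A nucleophilic site.

Step 15
Reactants: 21 tribromide of 20, 22 8-bromo-5,7,3',4'-tetra-O-benzyl-(+)-catechin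
Product: 23 protected trimer (tetradeca-O-benzyl tetrabromo catechin-(4α→8)-epicatechin-(4β→6)-catechin)
Conditions: 22 (3 equiv), BF3·OEt2 (0.2 equiv), 4 Å molecular sieves, CH2Cl2, −78 °C to −20 °C
Reagents that add atoms: none
Why: Friedel–Crafts alkylation with halogen capping, in which the ring C cation at C4 of the middle unit is attacked by C6 of 22 (its only free ring A carbon) on the face opposite the C3 benzyloxy group, so that the 3,4-trans (4β) centre should be set by substrate control.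

Step 16
Reactants: 23 protected trimer
Product: 24 catechin-(4α→8)-epicatechin-(4β→6)-catechin (CNP0178679.1)
Conditions: H2 (1 atm), Pd(OH)2/C, Et3N, THF–MeOH–H2O, rt
Reagents that add atoms: none
Why: Catalytic hydrogenolysis should cleave the fourteen benzyl ethers and the four aryl C–Br bonds in one operation, with Et3N taking up HBr so that the acid-labile interflavan bonds survive.

**Compound list**

1 | (+)-catechin, (2R,3S)-2-(3,4-dihydroxyphenyl)chromane-3,5,7-triol | Oc1cc(O)c2c(c1)O[C@H](c1ccc(O)c(O)c1)[C@@H](O)C2 | starting material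
2 | 5,7,3',4'-tetra-O-benzyl-(+)-catechin | c1ccccc1COc1cc(OCc3ccccc3)c2c(c1)O[C@H](c1ccc(OCc3ccccc3)c(OCc3ccccc3)c1)[C@@H](O)C2 | intermediate
3 | 3,5,7,3',4'-penta-O-benzyl-(+)-catechin | c1ccccc1COc1cc(OCc3ccccc3)c2c(c1)O[C@H](c1ccc(OCc3ccccc3)c(OCc3ccccc3)c1)[C@@H](OCc1ccccc1)C2 | intermediate
4 | 3,5,7,3',4'-penta-O-benzyl-4-(2-ethoxyethoxy)-(+)-catechin (C4 epimers) | c1ccccc1COc1cc(OCc3ccccc3)c2c(c1)O[C@H](c1ccc(OCc3ccccc3)c(OCc3ccccc3)c1)[C@@H](OCc1ccccc1)C2OCCOCC | intermediate
5 | 5-fluororesorcinol (5-fluorobenzene-1,3-diol) | Oc1cc(O)cc(F)c1 | starting material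
6 | 4α-(2-fluoro-4,6-dihydroxyphenyl)-3,5,7,3',4'-penta-O-benzyl-(+)-catechin (2R, 2,3-trans, 3,4-trans) | c1ccccc1COc1cc(OCc3ccccc3)c2c(c1)O[C@H](c1ccc(OCc3ccccc3)c(OCc3ccccc3)c1)[C@@H](OCc1ccccc1)[C@@H]2c1c(O)cc(O)cc1F | intermediate
7 | 4α-[2-fluoro-4,6-bis(benzyloxy)phenyl]-3,5,7,3',4'-penta-O-benzyl-(+)-catechin | c1ccccc1COc1cc(OCc3ccccc3)c2c(c1)O[C@H](c1ccc(OCc3ccccc3)c(OCc3ccccc3)c1)[C@@H](OCc1ccccc1)[C@@H]2c1c(OCc3ccccc3)cc(OCc3ccccc3)cc1F | intermediate
8 | (S)-4-benzyloxazolidin-2-one | O=C1N[C@@H](Cc2ccccc2)CO1 | starting material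
9 | benzyloxyacetyl chloride | O=C(Cl)COCc1ccccc1 | starting material
10 | (S)-4-benzyl-3-(benzyloxyacetyl)oxazolidin-2-one | O=C(COCc1ccccc1)N1[C@@H](Cc2ccccc2)COC1=O | intermediate
11 | 3,4-bis(benzyloxy)benzaldehyde | O=Cc1ccc(OCc2ccccc2)c(OCc2ccccc2)c1 | starting material
12 | dibutylboron Z-enolate of 10 (not isolated) | CCCCB(CCCC)O/C(=C\OCc1ccccc1)N1[C@@H](Cc2ccccc2)COC1=O | intermediate
13 | (S)-4-benzyl-3-[(2S,3R)-2-(benzyloxy)-3-[3,4-bis(benzyloxy)phenyl]-3-hydroxypropanoyl]oxazolidin-2-one | O[C@H](c1ccc(OCc2ccccc2)c(OCc2ccccc2)c1)[C@H](OCc1ccccc1)C(=O)N1[C@@H](Cc2ccccc2)COC1=O | intermediate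
14 | (2S,3R)-2-(benzyloxy)-3-[3,4-bis(benzyloxy)phenyl]-3-hydroxy-N-methoxy-N-methylpropanamide | O[C@H](c1ccc(OCc2ccccc2)c(OCc2ccccc2)c1)[C@H](OCc1ccccc1)C(=O)N(C)OC | intermediate
15 | (2S,3R)-2-(benzyloxy)-3-[3,4-bis(benzyloxy)phenyl]-3-(tert-butyldimethylsilyloxy)-N-methoxy-N-methylpropanamide | CC(C)(C)[Si](C)(C)O[C@H](c1ccc(OCc2ccccc2)c(OCc2ccccc2)c1)[C@H](OCc1ccccc1)C(=O)N(C)OC | intermediate
16 | (2S,3R)-2-(benzyloxy)-3-[3,4-bis(benzyloxy)phenyl]-3-(tert-butyldimethylsilyloxy)propanal | CC(C)(C)[Si](C)(C)O[C@H](c1ccc(OCc2ccccc2)c(OCc2ccccc2)c1)[C@H](OCc1ccccc1)C=O | intermediate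
17 | aryllithium from 7, lithium on the ring carbon between fluorine and benzyloxy (not isolated) | c1ccccc1COc1cc(OCc3ccccc3)c2c(c1)O[C@H](c1ccc(OCc3ccccc3)c(OCc3ccccc3)c1)[C@@H](OCc1ccccc1)[C@@H]2c1c(OCc3ccccc3)cc(OCc3ccccc3)c([Li])c1F | intermediate
18 | silyl ether carbinol: adduct of 17 and 16, C1 carbinol epimers, C3 oxygen as TBS ether (not isolated) | c1ccccc1COc1cc(OCc3ccccc3)c2c(c1)O[C@H](c1ccc(OCc3ccccc3)c(OCc3ccccc3)c1)[C@@H](OCc1ccccc1)[C@@H]2c1c(OCc3ccccc3)cc(OCc3ccccc3)c(C(O)[C@@H](OCc3ccccc3)[C@H](O[Si](C)(C)C(C)(C)C)c3ccc(OCc4ccccc4)c(OCc4ccccc4)c3)c1F | intermediate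
19 | open-chain 1,3-diol: 1-aryl-2-benzyloxy-3-[3,4-bis(benzyloxy)phenyl]propane-1,3-diol, aryl = 2-fluoro-4,6-bis(benzyloxy)-3-(penta-O-benzylcatechin-4α-yl)phenyl, C2 and C3 as in 16, C1 epimers | c1ccccc1COc1cc(OCc3ccccc3)c2c(c1)O[C@H](c1ccc(OCc3ccccc3)c(OCc3ccccc3)c1)[C@@H](OCc1ccccc1)[C@@H]2c1c(OCc3ccccc3)cc(OCc3ccccc3)c(C(O)[C@@H](OCc3ccccc3)[C@H](O)c3ccc(OCc4ccccc4)c(OCc4ccccc4)c3)c1F | intermediate
20 | penta-O-benzylcatechin-(4α→8)-3,5,7,3',4'-penta-O-benzyl-4-hydroxyepicatechin (middle unit 2R, 2,3-cis; C4 epimers) | c1ccccc1COc1cc(OCc3ccccc3)c2c(c1)O[C@H](c1ccc(OCc3ccccc3)c(OCc3ccccc3)c1)[C@@H](OCc1ccccc1)[C@@H]2c1c(OCc3ccccc3)cc(OCc3ccccc3)c2c1O[C@H](c1ccc(OCc3ccccc3)c(OCc3ccccc3)c1)[C@H](OCc1ccccc1)C2O | intermediate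
21 | tribromide of 20: 6,8-dibromo in the top unit, 6-bromo in the middle unit | c1ccccc1COc1c(Br)c(OCc3ccccc3)c2c(c1Br)O[C@H](c1ccc(OCc3ccccc3)c(OCc3ccccc3)c1)[C@@H](OCc1ccccc1)[C@@H]2c1c(OCc3ccccc3)c(Br)c(OCc3ccccc3)c2c1O[C@H](c1ccc(OCc3ccccc3)c(OCc3ccccc3)c1)[C@H](OCc1ccccc1)C2O | intermediate
22 | 8-bromo-5,7,3',4'-tetra-O-benzyl-(+)-catechin | c1ccccc1COc1cc(OCc3ccccc3)c2c(c1Br)O[C@H](c1ccc(OCc3ccccc3)c(OCc3ccccc3)c1)[C@@H](O)C2 | intermediate
23 | protected trimer: tetradeca-O-benzyl tetrabromo catechin-(4α→8)-epicatechin-(4β→6)-catechin, bottom 3-OH free, Br at C6 and C8 (top), C6 (middle), C8 (bottom) | c1ccccc1COc1c(Br)c(OCc3ccccc3)c2c(c1Br)O[C@H](c1ccc(OCc3ccccc3)c(OCc3ccccc3)c1)[C@@H](OCc1ccccc1)[C@@H]2c1c(OCc3ccccc3)c(Br)c(OCc3ccccc3)c2c1O[C@H](c1ccc(OCc3ccccc3)c(OCc3ccccc3)c1)[C@H](OCc1ccccc1)[C@H]2c1c(OCc3ccccc3)c(Br)c2c(c1OCc3ccccc3)C[C@H](O)[C@@H](c1ccc(OCc3ccccc3)c(OCc3ccccc3)c1)O2 | intermediate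
24 | catechin-(4α→8)-epicatechin-(4β→6)-catechin (CNP0178679.1) | Oc1cc(O)c2c(c1)O[C@H](c1ccc(O)c(O)c1)[C@@H](O)[C@@H]2c1c(O)cc(O)c2c1O[C@H](c1ccc(O)c(O)c1)[C@H](O)[C@H]2c1c(O)cc2c(c1O)C[C@H](O)[C@@H](c1ccc(O)c(O)c1)O2 | target

**Count and risks**

Total step count: 16. Longest linear sequence: 10 steps (steps 6–10, 11, 12, 13, 15, 16; the branch through steps 1–5 is equally long).

Step 12. The alkoxide may add too slowly to the doubly ortho-substituted fluoroarene, so that the dianion degrades on heating before ring closure. The fallback (carbonyl-activated SNAr) sets out from silyl ether carbinol 18, obtained by leaving out the fluoride treatment in step 11. Dess–Martin periodinane should oxidise the C4 carbinol to the aryl ketone silyl ether F1. HF·pyridine should free the C2 hydroxyl to give the β-hydroxy ketone F2. The ketone ortho to fluorine can now take up the negative charge, so Cs2CO3 in DMF at 0 °C should close ring C to the 2,3-cis 3-benzyloxychroman-4-one F3, with a short contact time to limit epimerisation at C3. NaBH4 reduction of the C4 ketone brings the route back to 20.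

Step 15. Attack by the hindered, bromine-deactivated C6 of the benzylated nucleophile may be too slow, so that the cation eliminates or is captured reversibly by oxygen. The fallback (free-phenol nucleophile) sets out from 22. BCl3 with pentamethylbenzene in CH2Cl2 at −78 °C should remove the four aryl benzyl ethers without touching the aryl bromide, giving 8-bromo-(+)-catechin F4. Its free phloroglucinol ring is far more nucleophilic, and coupling with 21 (BF3·OEt2 cat., THF–CH2Cl2) should give the partially protected trimer F5 at C6, the only free ring A carbon. Hydrogenolysis as in step 16 brings the route back to 24.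

Step 11. Deprotonation may be unselective (benzylic OCH2 groups or ring A protons of the top unit), or the ortho-fluoro aryllithium may lose LiF to an aryne. The fallback (halogen–lithium exchange instead of deprotonation) sets out from 6. NBS (1 equiv, −78 °C) should brominate the free resorcinol ring, the most activated ring, at the carbon para to one OH and ortho to fluorine, giving bromo-resorcinol adduct F6. Benzylation (BnBr, K2CO3) gives bromide F7. Bromine–lithium exchange with n-BuLi at −78 °C brings the route back to aryllithium 17, which is carried on as in step 11.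

**Further compounds**

F1 | step 12 | aryl ketone silyl ether (C4 ketone of 18) | c1ccccc1COc1cc(OCc3ccccc3)c2c(c1)O[C@H](c1ccc(OCc3ccccc3)c(OCc3ccccc3)c1)[C@@H](OCc1ccccc1)[C@@H]2c1c(OCc3ccccc3)cc(OCc3ccccc3)c(C(=O)[C@@H](OCc3ccccc3)[C@H](O[Si](C)(C)C(C)(C)C)c3ccc(OCc4ccccc4)c(OCc4ccccc4)c3)c1F
F2 | step 12 | β-hydroxy ketone (desilylated F1) | c1ccccc1COc1cc(OCc3ccccc3)c2c(c1)O[C@H](c1ccc(OCc3ccccc3)c(OCc3ccccc3)c1)[C@@H](OCc1ccccc1)[C@@H]2c1c(OCc3ccccc3)cc(OCc3ccccc3)c(C(=O)[C@@H](OCc3ccccc3)[C@H](O)c3ccc(OCc4ccccc4)c(OCc4ccccc4)c3)c1F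
F3 | step 12 | penta-O-benzylcatechin-(4α→8)-2,3-cis-3,5,7,3',4'-penta-O-benzyl-flavan-4-one (C4 ketone of 20) | c1ccccc1COc1cc(OCc3ccccc3)c2c(c1)O[C@H](c1ccc(OCc3ccccc3)c(OCc3ccccc3)c1)[C@@H](OCc1ccccc1)[C@@H]2c1c(OCc3ccccc3)cc(OCc3ccccc3)c2c1O[C@H](c1ccc(OCc3ccccc3)c(OCc3ccccc3)c1)[C@H](OCc1ccccc1)C2=O
F4 | step 15 | 8-bromo-(+)-catechin | Oc1cc(O)c2c(c1Br)O[C@H](c1ccc(O)c(O)c1)[C@@H](O)C2
F5 | step 15 | partially protected trimer (top and middle units as in 23, bottom unit 8-bromo with free hydroxyl groups) | c1ccccc1COc1c(Br)c(OCc3ccccc3)c2c(c1Br)O[C@H](c1ccc(OCc3ccccc3)c(OCc3ccccc3)c1)[C@@H](OCc1ccccc1)[C@@H]2c1c(OCc3ccccc3)c(Br)c(OCc3ccccc3)c2c1O[C@H](c1ccc(OCc3ccccc3)c(OCc3ccccc3)c1)[C@H](OCc1ccccc1)[C@H]2c1c(O)c(Br)c2c(c1O)C[C@H](O)[C@@H](c1ccc(O)c(O)c1)O2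
F6 | step 11 | bromo-resorcinol adduct: 4α-(3-bromo-2-fluoro-4,6-dihydroxyphenyl)-3,5,7,3',4'-penta-O-benzyl-(+)-catechin | c1ccccc1COc1cc(OCc3ccccc3)c2c(c1)O[C@H](c1ccc(OCc3ccccc3)c(OCc3ccccc3)c1)[C@@H](OCc1ccccc1)[C@@H]2c1c(O)cc(O)c(Br)c1F
F7 | step 11 | bromide: 4α-[3-bromo-2-fluoro-4,6-bis(benzyloxy)phenyl]-3,5,7,3',4'-penta-O-benzyl-(+)-catechin | c1ccccc1COc1cc(OCc3ccccc3)c2c(c1)O[C@H](c1ccc(OCc3ccccc3)c(OCc3ccccc3)c1)[C@@H](OCc1ccccc1)[C@@H]2c1c(OCc3ccccc3)cc(OCc3ccccc3)c(Br)c1F
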